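**Retrosynthetic overview**

1. The target is reached by global desilylation of its tetrasilyl ether; the C3–CH2Ar bond of the butanolide is cut by a 3,4-trans-selective lactone enolate alkylation into a C4-substituted butanolide and a (2S,3R)-dihydrobenzofuran-5-ylmethyl bromide.
2. Butanolide: the O1–C5 and C3–C4 bonds are made together by dichloroketene lactonization of an enantiopure (E)-1-alkenyl p-tolyl sulfoxide; sulfur chirality is relayed to C4, and the side-chain carbinol comes from a catalytic asymmetric alkynylation of silylated vanillin.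
3. Enabling feature: in the γ-lactone ring, C5 is an unsubstituted O–CH2 group next to the only non-epimerizable ring stereocentre C4, and C3 is a CH that is alkylated later; C5 can therefore carry the sulfur of a vinyl sulfoxide and C3 two chlorines as traceless activators, both removed with Bu3SnH.
4. Dihydrobenzofuran: the O1–C2–C3 ring is closed by enantioselective dirhodium-carbenoid 1,5 C–H insertion of an aryl diazoacetate built from methyl 5-iodovanillate and silylated vanillyl alcohol, then epimerized to 2,3-trans.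
5. Ring order: the γ-lactone (step 7) and the dihydrofuran ring (step 12) are formed in two separate branches from vanillin and joined in step 17; no ring is formed after the union.

Key step: step 7

Assumption: the absolute senses of induction in the three reagent-controlled steps (2, 7 and 12) are taken from the accepted transition-state models and are not recalled from a checked precedent; each controller (ligand, menthyl sulfinate, dirhodium catalyst) exists in both mirror-image forms, so a reversed sense would be answered by the enantiomeric controller without changing the route.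

Abbreviations: TBS = tert-butyldimethylsilyl; Tol = 4-methylphenyl; Ar = 4-(TBS-oxy)-3-methoxyphenyl.

**Route**

Step 1
Reactants: 1 vanillin (4-hydroxy-3-methoxybenzaldehyde)
Product: 2 4-(TBS-oxy)-3-methoxybenzaldehyde
Conditions: TBSCl, imidazole, DMF, rt
Reagents that add atoms: tert-butyldimethylsilyl chloride, CC(C)(C)[Si](C)(C)Cl
Why: Imidazole-promoted O-silylation masks the only acidic proton before the organometallic steps; no stereocentre is involved.

Step 2
Reactants: 2 4-(TBS-oxy)-3-methoxybenzaldehyde; 3 ethynyltrimethylsilane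
Product: 4 (S)-1-Ar-3-(trimethylsilyl)prop-2-yn-1-ol
Conditions: Me2Zn, (R,R)-ProPhenol (10 mol %), Ph3PO (20 mol %), toluene, 4 °C
Reagents that add atoms: none
Why: Catalytic asymmetric alkynylation of an aldehyde: the zinc alkynylide adds inside the dinuclear zinc–ProPhenol complex, which differentiates the aldehyde faces and sets the carbinol centre of the target (named S here only because the silylalkynyl group outranks the aryl group).

Step 3
Reactants: 4 (S)-1-Ar-3-(trimethylsilyl)prop-2-yn-1-ol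
Product: 5 (S)-1-Ar-1-(TBS-oxy)-3-(trimethylsilyl)prop-2-yne
Conditions: TBSCl, imidazole, DMF, rt
Reagents that add atoms: tert-butyldimethylsilyl chloride, CC(C)(C)[Si](C)(C)Cl
Why: O-silylation of the secondary carbinol with retention protects it against the Grignard, hydride and enolate steps.

Step 4
Reactants: 5 (S)-1-Ar-1-(TBS-oxy)-3-(trimethylsilyl)prop-2-yne
Product: 6 (R)-1-Ar-1-(TBS-oxy)prop-2-yne
Conditions: AgNO3 (10 mol %), acetone/H2O/CH2Cl2, rt
Reagents that add atoms: none
Why: Silver-catalysed protodesilylation through a silver acetylide cleaves only the C(sp)–Si bond and leaves both O–Si bonds and the carbinol centre untouched (the descriptor becomes R only because ethynyl ranks below aryl).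

Step 5
Reactants: 6 (R)-1-Ar-1-(TBS-oxy)prop-2-yne; 7 (1S,2R,5S)-(+)-menthyl (R)-p-toluenesulfinate
Product: 9 (S)-1-Ar-1-(TBS-oxy)-3-[(R)-p-tolylsulfinyl]prop-2-yne, via bromomagnesium acetylide 8 (not isolated)
Conditions: EtMgBr, THF, 0 °C to rt; then added to 7, toluene, −20 °C
Reagents that add atoms: none
Why: Andersen sulfoxide synthesis: the alkynyl Grignard reagent displaces mentholate at sulfur with inversion, so the sulfur configuration is fixed by the sulfinate and the carbinol centre is not involved.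

Step 6
Reactants: 9 (S)-1-Ar-1-(TBS-oxy)-3-[(R)-p-tolylsulfinyl]prop-2-yne
Product: 10 (1R,2E)-1-Ar-1-(TBS-oxy)-3-[(S)-p-tolylsulfinyl]prop-2-ene
Conditions: i-Bu2AlH, THF, −78 °C; aqueous Rochelle salt work-up
Reagents that add atoms: none
Why: Hydroalumination of a 1-alkynyl sulfoxide followed by protonolysis is a trans reduction that should give the E-alkenyl sulfoxide without touching sulfur or the carbinol centre (the sulfur descriptor changes to S only because vinyl ranks below tolyl).

Step 7
Reactants: 10 (1R,2E)-1-Ar-1-(TBS-oxy)-3-[(S)-p-tolylsulfinyl]prop-2-ene; 11 trichloroacetyl chloride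
Product: 15 (4S,5S)-3,3-dichloro-4-[(R)-Ar(TBS-oxy)methyl]-5-(p-tolylsulfanyl)oxolan-2-one, via dichloroketene 12 (not isolated), via acyloxysulfonium enolate 13 (not isolated), via thionium carboxylate 14 (not isolated)
Conditions: Zn–Cu couple, THF, −45 to 0 °C
Reagents that add atoms: none
Why: Zinc reduces 11 to dichloroketene 12, whose carbonyl carbon is attacked by the sulfinyl oxygen of 10 to give the acyloxysulfonium enolate 13; a charge-accelerated [3,3]-sigmatropic shift then joins the enolate carbon to the sulfoxide β-carbon (the C3–C4 bond of the butanolide) as the S–O bond breaks, and the carboxylate of the thionium ion 14 closes on the thionium carbon (the O1–C5 bond), the closest known reaction type being exactly this vinyl sulfoxide/dichloroketene lactonization (Marino lactonization, an additive Pummerer reaction) of 1-alkenyl p-tolyl sulfoxides. The only ring closed is the γ-lactone: the C–C bond forms pericyclically through a six-membered chair array and the C–O bond by 5-exo-trig addition of the carboxylate to the C=S+ bond. The C4 stereocentre is controlled by the sulfur stereocentre: with the p-tolyl group pseudo-equatorial the ketene unit is delivered to one face of the E-alkene only, so the (S)-sulfoxide should give the 4S-dichlorolactone (4R once chlorine and sulfur are removed), while the C5 centre, expected trans to the C4 side chain from suprafacial addition across the E-alkene, is erased in step 8. The step needs face selectivity in the presence of the resident carbinol centre and chemoselectivity for the sulfoxide: intramolecular delivery from sulfur makes sulfur the dominant controller, and the sulfinyl oxygen is by far the most nucleophilic site, the silyl ethers and arenes being inert to dichloroketene at low temperature.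

Step 8
Reactants: 15 (4S,5S)-3,3-dichloro-4-[(R)-Ar(TBS-oxy)methyl]-5-(p-tolylsulfanyl)oxolan-2-one
Product: 16 (4R)-4-[(R)-Ar(TBS-oxy)methyl]oxolan-2-one
Conditions: Bu3SnH (excess), AIBN (cat.), toluene, 100 °C
Reagents that add atoms: none
Why: Radical chain reduction (tin hydride dehalogenation and desulfurization): stannyl radicals abstract both chlorines and the arylthio group to give α-acyl and α-acyloxy radicals that take up hydrogen; C4 and the carbinol centre are not involved and the C5 centre disappears.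

Step 9
Reactants: 2 4-(TBS-oxy)-3-methoxybenzaldehyde
Product: 17 [4-(TBS-oxy)-3-methoxyphenyl]methanol
Conditions: NaBH4, MeOH, 0 °C
Reagents that add atoms: none
Why: Borohydride reduction of the aldehyde to the benzylic alcohol; no stereocentre is involved.

Step 10
Reactants: 17 [4-(TBS-oxy)-3-methoxyphenyl]methanol; 18 methyl 4-hydroxy-3-iodo-5-methoxybenzoate (methyl 5-iodovanillate)
Product: 19 methyl 3-iodo-5-methoxy-4-(Ar-methoxy)benzoate
Conditions: PPh3, DIAD, THF, 0 °C to rt
Reagents that add atoms: none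
Why: Mitsunobu etherification: the acidic phenol displaces the activated benzylic alkoxyphosphonium under neutral conditions that spare the aryl silyl ether.

Step 11
Reactants: 19 methyl 3-iodo-5-methoxy-4-(Ar-methoxy)benzoate; 20 ethyl diazoacetate
Product: 21 methyl 3-(1-diazo-2-ethoxy-2-oxoethyl)-5-methoxy-4-(Ar-methoxy)benzoate
Conditions: Pd(PPh3)4 (5 mol %), Ag2CO3 (0.5 equiv), Et3N, toluene, rt
Reagents that add atoms: none
Why: Palladium-catalysed cross-coupling of an aryl iodide with the C–H bond of an acceptor diazo compound (oxidative addition, silver-assisted deprotonative transfer of the diazoacetate, reductive elimination) keeps the diazo group and gives the aryl diazoacetate.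

Step 12
Reactants: 21 methyl 3-(1-diazo-2-ethoxy-2-oxoethyl)-5-methoxy-4-(Ar-methoxy)benzoate
Product: 23 3-ethyl 5-methyl (2S,3S)-2-Ar-7-methoxy-2,3-dihydro-1-benzofuran-3,5-dicarboxylate (2,3-trans), via cis diester 22 (not isolated)
Conditions: Rh2(R-PTTL)4 (dirhodium tetrakis[N-phthaloyl-(R)-tert-leucinate], 1 mol %), toluene, −60 °C; then DBU (cat.), rt
Reagents that add atoms: none
Why: Enantioselective intramolecular 1,5 C–H insertion of the donor/acceptor dirhodium carbenoid into the O-benzylic methylene closes the dihydrofuran ring, the chiral carboxylate ligands fixing C2 in the cis diester 22, and DBU then epimerizes C3 (α to the ester) to the more stable 2,3-trans isomer without affecting C2.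

Step 13
Reactants: 23 3-ethyl 5-methyl (2S,3S)-2-Ar-7-methoxy-2,3-dihydro-1-benzofuran-3,5-dicarboxylate
Product: 24 methyl (2S,3R)-2-Ar-3-(hydroxymethyl)-7-methoxy-2,3-dihydro-1-benzofuran-5-carboxylate
Conditions: LiBH4, THF, 0 °C to rt
Reagents that add atoms: none
Why: Chemoselective borohydride reduction: LiBH4 should reduce the aliphatic ethyl ester much faster than the electron-rich, conjugated methyl benzoate, and C3 is no longer epimerizable once reduced.

Step 14
Reactants: 24 methyl (2S,3R)-2-Ar-3-(hydroxymethyl)-7-methoxy-2,3-dihydro-1-benzofuran-5-carboxylate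
Product: 25 methyl (2S,3R)-2-Ar-3-[(TBS-oxy)methyl]-7-methoxy-2,3-dihydro-1-benzofuran-5-carboxylate
Conditions: TBSCl, imidazole, DMF, rt
Reagents that add atoms: tert-butyldimethylsilyl chloride, CC(C)(C)[Si](C)(C)Cl
Why: O-silylation of the primary alcohol so that it survives the enolate alkylation and leaves in the final fluoride step.

Step 15
Reactants: 25 methyl (2S,3R)-2-Ar-3-[(TBS-oxy)methyl]-7-methoxy-2,3-dihydro-1-benzofuran-5-carboxylate
Product: 26 {(2S,3R)-2-Ar-3-[(TBS-oxy)methyl]-7-methoxy-2,3-dihydro-1-benzofuran-5-yl}methanol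
Conditions: i-Bu2AlH, CH2Cl2, −78 °C; aqueous Rochelle salt work-up
Reagents that add atoms: none
Why: Aluminium hydride reduction of the benzoate to the benzylic alcohol, which leaves aryl and alkyl silyl ethers intact.

Step 16
Reactants: 26 {(2S,3R)-2-Ar-3-[(TBS-oxy)methyl]-7-methoxy-2,3-dihydro-1-benzofuran-5-yl}methanol
Product: 27 (2S,3R)-5-(bromomethyl)-2-Ar-3-[(TBS-oxy)methyl]-7-methoxy-2,3-dihydro-1-benzofuran
Conditions: CBr4, PPh3, CH2Cl2, 0 °C; used at once
Reagents that add atoms: carbon tetrabromide, BrC(Br)(Br)Br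
Why: Appel bromination converts the primary benzylic alcohol into the bromide under neutral conditions.

Step 17
Reactants: 16 (4R)-4-[(R)-Ar(TBS-oxy)methyl]oxolan-2-one; 27 (2S,3R)-5-(bromomethyl)-2-Ar-3-[(TBS-oxy)methyl]-7-methoxy-2,3-dihydro-1-benzofuran
Product: 29 (3R,4R)-3-({(2S,3R)-2-Ar-3-[(TBS-oxy)methyl]-7-methoxy-2,3-dihydro-1-benzofuran-5-yl}methyl)-4-[(R)-Ar(TBS-oxy)methyl]oxolan-2-one, via lithium enolate 28 (not isolated)
Conditions: LiN(SiMe3)2, THF, −78 °C; then 27, HMPA, −78 to −40 °C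
Reagents that add atoms: none
Why: Lactone enolate alkylation (SN2): the benzylic bromide approaches the enolate 28 on the face anti to the C4 side chain, which should give the 3,4-trans lactone and so set C3 as R.

Step 18
Reactants: 29 (3R,4R)-3-({(2S,3R)-2-Ar-3-[(TBS-oxy)methyl]-7-methoxy-2,3-dihydro-1-benzofuran-5-yl}methyl)-4-[(R)-Ar(TBS-oxy)methyl]oxolan-2-one
Product: 30 (3R,4R)-3-{[(2S,3R)-2-(4-hydroxy-3-methoxyphenyl)-3-(hydroxymethyl)-7-methoxy-2,3-dihydro-1-benzofuran-5-yl]methyl}-4-[(R)-hydroxy(4-hydroxy-3-methoxyphenyl)methyl]oxolan-2-one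
Conditions: Bu4NF, AcOH (1:1), THF, 0 °C to rt
Reagents that add atoms: none
Why: Fluoride-mediated desilylation of the four silyl ethers under acetic acid buffering avoids the base and acid sensitivity of the p-hydroxybenzylic carbinol, the lactone and the 2-aryl dihydrobenzofuran; no stereocentre is touched.

**Compound list**

1 | vanillin | COc1cc(C=O)ccc1O | starting material
2 | 4-(TBS-oxy)-3-methoxybenzaldehyde | COc1cc(C=O)ccc1O[Si](C)(C)C(C)(C)C | intermediate
3 | ethynyltrimethylsilane | C#C[Si](C)(C)C | starting material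
4 | (S)-1-Ar-3-(trimethylsilyl)prop-2-yn-1-ol | C[Si](C)(C)C#C[C@@H](O)c1ccc(O[Si](C)(C)C(C)(C)C)c(OC)c1 | intermediate
5 | (S)-1-Ar-1-(TBS-oxy)-3-(trimethylsilyl)prop-2-yne | C[Si](C)(C)C#C[C@@H](O[Si](C)(C)C(C)(C)C)c1ccc(O[Si](C)(C)C(C)(C)C)c(OC)c1 | intermediate
6 | (R)-1-Ar-1-(TBS-oxy)prop-2-yne | C#C[C@@H](O[Si](C)(C)C(C)(C)C)c1ccc(O[Si](C)(C)C(C)(C)C)c(OC)c1 | intermediate
7 | (1S,2R,5S)-(+)-menthyl (R)-p-toluenesulfinate | CC(C)[C@H]1CC[C@H](C)C[C@@H]1O[S@@](=O)c1ccc(C)cc1 | starting material
8 | bromomagnesium acetylide of 6 (not isolated) | Br[Mg]C#C[C@@H](O[Si](C)(C)C(C)(C)C)c1ccc(O[Si](C)(C)C(C)(C)C)c(OC)c1 | intermediate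
9 | (S)-1-Ar-1-(TBS-oxy)-3-[(R)-p-tolylsulfinyl]prop-2-yne | Cc1ccc(cc1)[S@@](=O)C#C[C@@H](O[Si](C)(C)C(C)(C)C)c1ccc(O[Si](C)(C)C(C)(C)C)c(OC)c1 | intermediate
10 | (1R,2E)-1-Ar-1-(TBS-oxy)-3-[(S)-p-tolylsulfinyl]prop-2-ene | Cc1ccc(cc1)[S@@](=O)/C=C/[C@@H](O[Si](C)(C)C(C)(C)C)c1ccc(O[Si](C)(C)C(C)(C)C)c(OC)c1 | intermediate
11 | trichloroacetyl chloride | ClC(Cl)(Cl)C(Cl)=O | starting material
12 | dichloroketene (not isolated) | ClC(Cl)=C=O | intermediate
13 | acyloxysulfonium enolate from 10 and 12 (not isolated) | Cc1ccc(cc1)[S@@+](OC([O-])=C(Cl)Cl)/C=C/[C@@H](O[Si](C)(C)C(C)(C)C)c1ccc(O[Si](C)(C)C(C)(C)C)c(OC)c1 | intermediate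
14 | thionium carboxylate after the [3,3] shift (not isolated) | Cc1ccc(cc1)[S+]=C[C@H]([C@@H](O[Si](C)(C)C(C)(C)C)c1ccc(O[Si](C)(C)C(C)(C)C)c(OC)c1)C(Cl)(Cl)C([O-])=O | intermediate
15 | (4S,5S)-3,3-dichloro-4-[(R)-Ar(TBS-oxy)methyl]-5-(p-tolylsulfanyl)oxolan-2-one | O=C1O[C@@H](Sc2ccc(C)cc2)[C@H]([C@@H](O[Si](C)(C)C(C)(C)C)c2ccc(O[Si](C)(C)C(C)(C)C)c(OC)c2)C1(Cl)Cl | intermediate
16 | (4R)-4-[(R)-Ar(TBS-oxy)methyl]oxolan-2-one | O=C1OC[C@H]([C@@H](O[Si](C)(C)C(C)(C)C)c2ccc(O[Si](C)(C)C(C)(C)C)c(OC)c2)C1 | intermediate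
17 | [4-(TBS-oxy)-3-methoxyphenyl]methanol | COc1cc(CO)ccc1O[Si](C)(C)C(C)(C)C | intermediate
18 | methyl 4-hydroxy-3-iodo-5-methoxybenzoate | COC(=O)c1cc(I)c(O)c(OC)c1 | starting material
19 | methyl 3-iodo-5-methoxy-4-(Ar-methoxy)benzoate | COC(=O)c1cc(I)c(OCc2ccc(O[Si](C)(C)C(C)(C)C)c(OC)c2)c(OC)c1 | intermediate
20 | ethyl diazoacetate | CCOC(=O)C=[N+]=[N-] | starting material
21 | methyl 3-(1-diazo-2-ethoxy-2-oxoethyl)-5-methoxy-4-(Ar-methoxy)benzoate | CCOC(=O)C(=[N+]=[N-])c1cc(C(=O)OC)cc(OC)c1OCc1ccc(O[Si](C)(C)C(C)(C)C)c(OC)c1 | intermediate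
22 | 3-ethyl 5-methyl (2S,3R)-2-Ar-7-methoxy-2,3-dihydro-1-benzofuran-3,5-dicarboxylate, 2,3-cis (not isolated) | CCOC(=O)[C@H]1[C@@H](c2ccc(O[Si](C)(C)C(C)(C)C)c(OC)c2)Oc2c(OC)cc(C(=O)OC)cc21 | intermediate
23 | 3-ethyl 5-methyl (2S,3S)-2-Ar-7-methoxy-2,3-dihydro-1-benzofuran-3,5-dicarboxylate, 2,3-trans | CCOC(=O)[C@@H]1[C@@H](c2ccc(O[Si](C)(C)C(C)(C)C)c(OC)c2)Oc2c(OC)cc(C(=O)OC)cc21 | intermediate
24 | methyl (2S,3R)-2-Ar-3-(hydroxymethyl)-7-methoxy-2,3-dihydro-1-benzofuran-5-carboxylate | OC[C@@H]1[C@@H](c2ccc(O[Si](C)(C)C(C)(C)C)c(OC)c2)Oc2c(OC)cc(C(=O)OC)cc21 | intermediate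
25 | methyl (2S,3R)-2-Ar-3-[(TBS-oxy)methyl]-7-methoxy-2,3-dihydro-1-benzofuran-5-carboxylate | CC(C)(C)[Si](C)(C)OC[C@@H]1[C@@H](c2ccc(O[Si](C)(C)C(C)(C)C)c(OC)c2)Oc2c(OC)cc(C(=O)OC)cc21 | intermediate
26 | {(2S,3R)-2-Ar-3-[(TBS-oxy)methyl]-7-methoxy-2,3-dihydro-1-benzofuran-5-yl}methanol | CC(C)(C)[Si](C)(C)OC[C@@H]1[C@@H](c2ccc(O[Si](C)(C)C(C)(C)C)c(OC)c2)Oc2c(OC)cc(CO)cc21 | intermediate
27 | (2S,3R)-5-(bromomethyl)-2-Ar-3-[(TBS-oxy)methyl]-7-methoxy-2,3-dihydro-1-benzofuran | CC(C)(C)[Si](C)(C)OC[C@@H]1[C@@H](c2ccc(O[Si](C)(C)C(C)(C)C)c(OC)c2)Oc2c(OC)cc(CBr)cc21 | intermediate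
28 | lithium enolate of 16 (not isolated) | [Li]OC1=C[C@@H]([C@@H](O[Si](C)(C)C(C)(C)C)c2ccc(O[Si](C)(C)C(C)(C)C)c(OC)c2)CO1 | intermediate
29 | (3R,4R)-3-({(2S,3R)-2-Ar-3-[(TBS-oxy)methyl]-7-methoxy-2,3-dihydro-1-benzofuran-5-yl}methyl)-4-[(R)-Ar(TBS-oxy)methyl]oxolan-2-one | O=C1OC[C@H]([C@@H](O[Si](C)(C)C(C)(C)C)c2ccc(O[Si](C)(C)C(C)(C)C)c(OC)c2)[C@H]1Cc1cc(OC)c2O[C@H](c3ccc(O[Si](C)(C)C(C)(C)C)c(OC)c3)[C@@H](CO[Si](C)(C)C(C)(C)C)c2c1 | intermediate
30 | (3R,4R)-3-{[(2S,3R)-2-(4-hydroxy-3-methoxyphenyl)-3-(hydroxymethyl)-7-methoxy-2,3-dihydro-1-benzofuran-5-yl]methyl}-4-[(R)-hydroxy(4-hydroxy-3-methoxyphenyl)methyl]oxolan-2-one | O=C1OC[C@H]([C@@H](O)c2ccc(O)c(OC)c2)[C@H]1Cc1cc(OC)c2O[C@H](c3ccc(O)c(OC)c3)[C@@H](CO)c2c1 | target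

**Step count and risks**

Total step count: 18. Longest linear sequence: 11 steps (steps 1, 9, 10, 11, 12, 13, 14, 15, 16, 17, 18).

Steps most likely to fail:

Step 7. The chirality transfer from sulfur may erode if C–C bond formation becomes stepwise instead of sigmatropic, and zinc chloride formed during ketene generation may ionize the benzylic silyl ether. The fallback replaces the sigmatropic lactonization by an auxiliary-controlled aldol; it sets out from 2 and comes back at 16. (R)-4-Benzyloxazolidin-2-one would be N-acylated with methyl 4-chloro-4-oxobutanoate (n-BuLi, THF, −78 °C) to give the succinoyl imide F1. A magnesium chloride-catalysed anti-selective Evans-type aldol addition of F1 to 2 (MgCl2, Et3N, Me3SiCl, EtOAc, rt) should give the anti aldol trimethylsilyl ether F2, in which both future lactone-side stereocentres are set by the auxiliary. LiBH4 (THF, 0 °C) would cleave the auxiliary reductively, and the freed primary alcohol should close onto the methyl ester to give the trimethylsilyloxy lactone F3. Citric acid in methanol would then give the hydroxy lactone F4, and TBSCl/imidazole would return 16.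

Step 8. The radical chain may stall after dechlorination, leaving the C–S bond of the thioacetal intact. The fallback abandons the one-pot radical reduction for two separate reductions of different type; it sets out from 15 and comes back at 16. Zn dust in AcOH (rt) would remove both chlorines through the zinc enolate to give the arylthio lactone F5, and Raney Ni in EtOH (rt) would hydrogenolyse the C–S bond to give 16.

Step 13. Chemoselectivity may be lost, either by partial reduction of the benzoate or by sluggish reduction of the hindered ethyl ester. The fallback reduces both esters and re-differentiates the two alcohols by oxidation state; it sets out from 23 and comes back at 26, replacing steps 13 to 15. i-Bu2AlH (CH2Cl2, −78 to 0 °C) would reduce both esters to the diol F6. MnO2 (CH2Cl2, rt) should oxidize only the benzylic alcohol, giving the hydroxy aldehyde F7. TBSCl/imidazole would give the silyloxy aldehyde F8, and NaBH4 (MeOH, 0 °C) would give 26.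

**Further compounds**

F1 | step 7 | methyl 4-[(4R)-4-benzyl-2-oxooxazolidin-3-yl]-4-oxobutanoate | COC(=O)CCC(=O)N1[C@H](Cc2ccccc2)COC1=O
F2 | step 7 | methyl 4-Ar-3-{[(4R)-4-benzyl-2-oxooxazolidin-3-yl]carbonyl}-4-(trimethylsilyloxy)butanoate, anti, configured as C4 and the carbinol carbon of 16 | COC(=O)C[C@@H]([C@@H](O[Si](C)(C)C)c1ccc(O[Si](C)(C)C(C)(C)C)c(OC)c1)C(=O)N1[C@H](Cc2ccccc2)COC1=O
F3 | step 7 | (4R)-4-[(R)-Ar(trimethylsilyloxy)methyl]oxolan-2-one | O=C1OC[C@H]([C@@H](O[Si](C)(C)C)c2ccc(O[Si](C)(C)C(C)(C)C)c(OC)c2)C1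
F4 | step 7 | (4R)-4-[(R)-Ar(hydroxy)methyl]oxolan-2-one | O=C1OC[C@H]([C@@H](O)c2ccc(O[Si](C)(C)C(C)(C)C)c(OC)c2)C1
F5 | step 8 | (4S,5S)-4-[(R)-Ar(TBS-oxy)methyl]-5-(p-tolylsulfanyl)oxolan-2-one | O=C1O[C@@H](Sc2ccc(C)cc2)[C@H]([C@@H](O[Si](C)(C)C(C)(C)C)c2ccc(O[Si](C)(C)C(C)(C)C)c(OC)c2)C1
F6 | step 13 | [(2S,3R)-2-Ar-7-methoxy-2,3-dihydro-1-benzofuran-3,5-diyl]dimethanol | OC[C@@H]1[C@@H](c2ccc(O[Si](C)(C)C(C)(C)C)c(OC)c2)Oc2c(OC)cc(CO)cc21
F7 | step 13 | (2S,3R)-2-Ar-3-(hydroxymethyl)-7-methoxy-2,3-dihydro-1-benzofuran-5-carbaldehyde | OC[C@@H]1[C@@H](c2ccc(O[Si](C)(C)C(C)(C)C)c(OC)c2)Oc2c(OC)cc(C=O)cc21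
F8 | step 13 | (2S,3R)-2-Ar-3-[(TBS-oxy)methyl]-7-methoxy-2,3-dihydro-1-benzofuran-5-carbaldehyde | CC(C)(C)[Si](C)(C)OC[C@@H]1[C@@H](c2ccc(O[Si](C)(C)C(C)(C)C)c(OC)c2)Oc2c(OC)cc(C=O)cc21
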